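The seven-membered ketone ring is traced back to an indenone by a formal 1,3-acyl shift. The ketone carbon is parked on C8, the methine shared by the indane and cycloheptenone rings, so that this ring contracts to an indenone carrying a side-chain aryl triflate (ring B, the central resorcinol ring). A palladium-catalysed reductive Heck cyclisation bonds C8 to the ring B carbon ortho to the later ketone site: it closes the indane ring, makes C8 a spiro quaternary centre and, by syn addition of aryl and hydride across the ring-locked alkene, sets the neighbouring diaryl methine C7. Haller–Bauer cleavage (retention at C8) and Friedel–Crafts acylation of ring B then return the acyl group, expanding the five- to the seven-membered ring.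

Key step: step 9

Labels used: ring A = resorcinol ring carrying the C=O and C7; ring B = central resorcinol ring; C7 = CH(4-hydroxyphenyl) on ring A; C8 = ring-fusion CH; C10 = CH(4-hydroxyphenyl) and C9 = CH(3,5-dihydroxyphenyl) of the five-membered ring. In these labels the target is (7S,8R,9S,10S).

Assumption: the (S)-SEGPHOS–rhodium catalyst gives the (S)-lactone 3, following the known (R)-ligand to (R)-product sense for coumarin itself.

Step 1
Reactants: 1 5,7-dimethoxycoumarin; 2 (3,5-dimethoxyphenyl)boronic acid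
Product: 3 (4S)-4-(3,5-dimethoxyphenyl)-5,7-dimethoxy-3,4-dihydro-2H-chromen-2-one
Conditions: Rh(acac)(C2H4)2 (3 mol %), (S)-SEGPHOS (3.3 mol %), 2 (3 equiv), dioxane/H2O 10:1, 60 °C
Reagents that add atoms: none
Why: Rhodium-catalysed asymmetric 1,4-addition of an arylboronic acid to the coumarin (Hayashi–Miyaura reaction), in which the chiral bisphosphine–rhodium aryl selects the enone face and sets C9 (C4 of the lactone) as S.

Step 2
Reactants: 3; 4 1-bromo-4-methoxybenzene
Product: 5 (3S,4S)-4-(3,5-dimethoxyphenyl)-5,7-dimethoxy-3-(4-methoxyphenyl)-3,4-dihydro-2H-chromen-2-one (3,4-trans)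
Conditions: LiN(SiMe3)2, THF, −78 °C; ZnCl2; then Pd(dba)2 (5 mol %), P(t-Bu)3 (10 mol %), 4, rt to 50 °C
Reagents that add atoms: none
Why: Palladium-catalysed α-arylation of the zinc lactone enolate, in which the aryl group enters anti to the C4 aryl group and the acidic C3–H lets the product settle as the trans isomer, setting C10.

Step 3
Reactants: 5
Product: 6 (3S,4S)-4-(3,5-dimethoxyphenyl)-5,7-dimethoxy-3-(4-methoxyphenyl)-3,4-dihydro-2H-chromen-2-ol (lactol, both anomers)
Conditions: i-Bu2AlH (1.1 equiv), CH2Cl2, −78 °C; Rochelle salt work-up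
Reagents that add atoms: none
Why: Partial reduction of the lactone to the lactol, which stops at the aluminium hemiacetal at low temperature and leaves the α-aryl centre untouched.

Step 4
Reactants: 6
Product: 7 2-[(1S,2R)-1-(3,5-dimethoxyphenyl)-2-(4-methoxyphenyl)but-3-yn-1-yl]-3,5-dimethoxyphenol
Conditions: Me3SiCHN2 (1.5 equiv), LiN(i-Pr)2 (2.6 equiv), THF, −78 °C to 0 °C; NH4Cl work-up
Reagents that add atoms: (trimethylsilyl)diazomethane, C[Si](C)(C)C=[N+]=[N-]
Why: Colvin homologation of the ring-opened lactol aldehyde (addition, Peterson elimination, carbene 1,2-hydrogen shift) gives the terminal alkyne and frees the phenol; cold, irreversible trapping of the aldehyde should protect the α-aryl centre.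

Step 5
Reactants: 7; 8 1-iodo-4-methoxybenzene
Product: 9 2-[(1S,2S)-1-(3,5-dimethoxyphenyl)-2,4-bis(4-methoxyphenyl)but-3-yn-1-yl]-3,5-dimethoxyphenol
Conditions: Pd(PPh3)2Cl2 (2 mol %), CuI (4 mol %), Et3N, THF, rt
Reagents that add atoms: none
Why: Sonogashira coupling of the terminal alkyne with the aryl iodide under mild amine conditions that tolerate the free phenol.

Step 6
Reactants: 9
Product: 10 {2-[(1S,2S)-1-(3,5-dimethoxyphenyl)-2,4-bis(4-methoxyphenyl)but-3-yn-1-yl]-3,5-dimethoxyphenoxy}tri(propan-2-yl)silane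
Conditions: i-Pr3SiCl, imidazole, DMF, rt
Reagents that add atoms: chlorotri(propan-2-yl)silane, CC(C)[Si](Cl)(C(C)C)C(C)C
Why: Silylation of the phenol keeps the phenoxide from adding to the alkyne in the next palladium step.

Step 7
Reactants: 10; 11 2-bromo-3,5-dimethoxybenzaldehyde
Product: 12 2-[(1S,2S)-2-(3,5-dimethoxyphenyl)-2-{2,4-dimethoxy-6-[tri(propan-2-yl)silyloxy]phenyl}-1-(4-methoxyphenyl)ethyl]-4,6-dimethoxy-3-(4-methoxyphenyl)-1H-inden-1-one
Conditions: Pd(OAc)2 (10 mol %), NaOAc (3 equiv), n-Bu4NCl (1 equiv), DMF, 100 °C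
Reagents that add atoms: none
Why: Larock indenone annulation, in which the hindered arylpalladium delivers its aryl group to the alkyne carbon bearing the 4-methoxyphenyl group, so the bulky branched substituent ends up at C2 next to the carbonyl formed from the aldehyde.

Step 8
Reactants: 12
Product: 14 2-[(1S,2S)-1-(3,5-dimethoxyphenyl)-2-[4,6-dimethoxy-3-(4-methoxyphenyl)-1-oxo-1H-inden-2-yl]-2-(4-methoxyphenyl)ethyl]-3,5-dimethoxyphenyl trifluoromethanesulfonate, via free phenol 13 (not isolated)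
Conditions: HF·pyridine, THF, 0 °C to rt; then Tf2O, pyridine, CH2Cl2, −20 °C
Reagents that add atoms: trifluoromethanesulfonic anhydride, O=S(=O)(OS(=O)(=O)C(F)(F)F)C(F)(F)F
Why: Acidic desilylation followed by O-sulfonylation turns the former lactone oxygen into the leaving group on ring B under conditions too weakly basic to touch the acidic C–H next to the indenone.

Step 9
Reactants: 14
Product: 15 (1S,2S,3S,3'S)-3-(3,5-dimethoxyphenyl)-4,4',6,6'-tetramethoxy-2,3'-bis(4-methoxyphenyl)-2,3-dihydrospiro[indene-1,2'-inden]-1'(3'H)-one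
Conditions: Pd(OAc)2 (10 mol %), rac-BINAP (12 mol %), HCO2Na (2.5 equiv, added slowly), DMF, 90 °C
Reagents that add atoms: none
Why: Zerovalent palladium inserts into the aryl triflate, the arylpalladium adds syn across the indenone C2=C3 bond (aryl to C2, palladium to C3), and the tertiary benzylic alkylpalladium, which has no β-hydrogen because C2 is now quaternary, is reduced by formate (decarboxylation to a palladium hydride, then C–H reductive elimination with retention). The closest known reactions are intramolecular reductive Heck cyclisations, among them the dearomative reductive Heck reaction of 2,3-disubstituted indoles and the anti-Michael 5-exo closures of α-substituted acrylamides to oxindoles. One ring is closed, the indane ring, by 5-exo-trig carbopalladation that forms the bond from the spiro carbon (C8) to ring B. C8 and the adjacent CH(aryl) (C7) are set together by the syn addition across the ring-locked alkene, so the new hydrogen is cis to ring B. The alkene face is chosen by the side-chain CH(4-methoxyphenyl) centre (C10), whose hydrogen lies in the indenone plane (allylic strain), so that its aryl group ends up on the carbonyl side, anti to C7. The step needs insertion to outrun direct reduction of the arylpalladium (slow formate addition, strained intramolecular acceptor) and exo rather than endo closure (three-atom tether).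

Step 10
Reactants: 15
Product: 16 2-{(S)-[(1R,2S,3S)-3-(3,5-dimethoxyphenyl)-4,6-dimethoxy-2-(4-methoxyphenyl)-2,3-dihydro-1H-inden-1-yl](4-methoxyphenyl)methyl}-3,5-dimethoxybenzoic acid
Conditions: KOt-Bu (10 equiv), H2O (3 equiv), THF, 0 °C to rt; then 1 M HCl
Reagents that add atoms: water, O
Why: Haller–Bauer cleavage of the non-enolisable aryl ketone by hydroxide expels the benzylic carbanion at C8 with relief of spiro strain, and front-side protonation by the tethered nascent carboxyl group should give retention, placing the C8 hydrogen where the acyl group was (cis to the C10 aryl group).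

Step 11
Reactants: 16
Product: 17 heptamethyl ether of the target, (7S,8R,9S,10S)
Conditions: (CF3CO)2O, CF3CO2H (cat.), CH2Cl2, 0 °C to rt
Reagents that add atoms: none
Why: Intramolecular Friedel–Crafts acylation through the mixed trifluoroacetic anhydride at the ring B carbon ortho to C8, which is ortho and para to two methoxy groups and the only activated position the tether reaches, closes the seven-membered ring.

Step 12
Reactants: 17
Product: 18 CNP0116600.1, the heptaphenol target, (7S,8R,9S,10S)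
Conditions: BBr3 (14 equiv), CH2Cl2, −78 °C to rt; then MeOH, H2O
Reagents that add atoms: none
Why: Lewis-acid cleavage of all seven aryl methyl ethers, the standard deprotection for permethylated resveratrol oligomers, which involves no stereocentre.

Compound list
1 | 5,7-dimethoxy-2H-chromen-2-one (5,7-dimethoxycoumarin) | O=C1C=Cc2c(OC)cc(OC)cc2O1 | starting material
2 | (3,5-dimethoxyphenyl)boronic acid | OB(O)c1cc(OC)cc(OC)c1 | starting material
3 | (4S)-4-(3,5-dimethoxyphenyl)-5,7-dimethoxy-3,4-dihydro-2H-chromen-2-one | O=C1C[C@@H](c2cc(OC)cc(OC)c2)c2c(OC)cc(OC)cc2O1 | intermediate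
4 | 1-bromo-4-methoxybenzene | COc1ccc(Br)cc1 | starting material
5 | (3S,4S)-4-(3,5-dimethoxyphenyl)-5,7-dimethoxy-3-(4-methoxyphenyl)-3,4-dihydro-2H-chromen-2-one | O=C1[C@H](c2ccc(OC)cc2)[C@@H](c2cc(OC)cc(OC)c2)c2c(OC)cc(OC)cc2O1 | intermediate
6 | (3S,4S)-4-(3,5-dimethoxyphenyl)-5,7-dimethoxy-3-(4-methoxyphenyl)-3,4-dihydro-2H-chromen-2-ol (anomer mixture) | OC1[C@H](c2ccc(OC)cc2)[C@@H](c2cc(OC)cc(OC)c2)c2c(OC)cc(OC)cc2O1 | intermediate
7 | 2-[(1S,2R)-1-(3,5-dimethoxyphenyl)-2-(4-methoxyphenyl)but-3-yn-1-yl]-3,5-dimethoxyphenol | C#C[C@H](c1ccc(OC)cc1)[C@@H](c1cc(OC)cc(OC)c1)c1c(O)cc(OC)cc1OC | intermediate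
8 | 1-iodo-4-methoxybenzene | COc1ccc(I)cc1 | starting material
9 | 2-[(1S,2S)-1-(3,5-dimethoxyphenyl)-2,4-bis(4-methoxyphenyl)but-3-yn-1-yl]-3,5-dimethoxyphenol | COc1ccc(cc1)C#C[C@H](c1ccc(OC)cc1)[C@@H](c1cc(OC)cc(OC)c1)c1c(O)cc(OC)cc1OC | intermediate
10 | {2-[(1S,2S)-1-(3,5-dimethoxyphenyl)-2,4-bis(4-methoxyphenyl)but-3-yn-1-yl]-3,5-dimethoxyphenoxy}tri(propan-2-yl)silane | COc1ccc(cc1)C#C[C@H](c1ccc(OC)cc1)[C@@H](c1cc(OC)cc(OC)c1)c1c(O[Si](C(C)C)(C(C)C)C(C)C)cc(OC)cc1OC | intermediate
11 | 2-bromo-3,5-dimethoxybenzaldehyde | O=Cc1cc(OC)cc(OC)c1Br | starting material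
12 | 2-[(1S,2S)-2-(3,5-dimethoxyphenyl)-2-{2,4-dimethoxy-6-[tri(propan-2-yl)silyloxy]phenyl}-1-(4-methoxyphenyl)ethyl]-4,6-dimethoxy-3-(4-methoxyphenyl)-1H-inden-1-one | O=C1c2cc(OC)cc(OC)c2C(c2ccc(OC)cc2)=C1[C@H](c1ccc(OC)cc1)[C@@H](c1cc(OC)cc(OC)c1)c1c(O[Si](C(C)C)(C(C)C)C(C)C)cc(OC)cc1OC | intermediate
13 | 2-[(1S,2S)-2-(3,5-dimethoxyphenyl)-2-(2-hydroxy-4,6-dimethoxyphenyl)-1-(4-methoxyphenyl)ethyl]-4,6-dimethoxy-3-(4-methoxyphenyl)-1H-inden-1-one | O=C1c2cc(OC)cc(OC)c2C(c2ccc(OC)cc2)=C1[C@H](c1ccc(OC)cc1)[C@@H](c1cc(OC)cc(OC)c1)c1c(O)cc(OC)cc1OC | intermediate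
14 | 2-[(1S,2S)-1-(3,5-dimethoxyphenyl)-2-[4,6-dimethoxy-3-(4-methoxyphenyl)-1-oxo-1H-inden-2-yl]-2-(4-methoxyphenyl)ethyl]-3,5-dimethoxyphenyl trifluoromethanesulfonate | O=C1c2cc(OC)cc(OC)c2C(c2ccc(OC)cc2)=C1[C@H](c1ccc(OC)cc1)[C@@H](c1cc(OC)cc(OC)c1)c1c(OS(=O)(=O)C(F)(F)F)cc(OC)cc1OC | intermediate
15 | (1S,2S,3S,3'S)-3-(3,5-dimethoxyphenyl)-4,4',6,6'-tetramethoxy-2,3'-bis(4-methoxyphenyl)-2,3-dihydrospiro[indene-1,2'-inden]-1'(3'H)-one | O=C1c2cc(OC)cc(OC)c2[C@H](c2ccc(OC)cc2)[C@@]13c2cc(OC)cc(OC)c2[C@H](c2cc(OC)cc(OC)c2)[C@H]3c1ccc(OC)cc1 | intermediate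
16 | 2-{(S)-[(1R,2S,3S)-3-(3,5-dimethoxyphenyl)-4,6-dimethoxy-2-(4-methoxyphenyl)-2,3-dihydro-1H-inden-1-yl](4-methoxyphenyl)methyl}-3,5-dimethoxybenzoic acid | OC(=O)c1cc(OC)cc(OC)c1[C@H](c1ccc(OC)cc1)[C@@H]1c2cc(OC)cc(OC)c2[C@H](c2cc(OC)cc(OC)c2)[C@H]1c1ccc(OC)cc1 | intermediate
17 | heptamethyl ether of the target: dibenzocycloheptenone fused through C8 and ring B to the 2,3-diarylindane, all seven phenols as methyl ethers, (7S,8R,9S,10S) | O=C1c2cc(OC)cc(OC)c2[C@H](c2ccc(OC)cc2)[C@@H]2c3c1c(OC)cc(OC)c3[C@H](c1cc(OC)cc(OC)c1)[C@H]2c1ccc(OC)cc1 | intermediate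
18 | CNP0116600.1: heptahydroxy dibenzocycloheptenone–indane, (7S,8R,9S,10S) | O=C1c2cc(O)cc(O)c2[C@H](c2ccc(O)cc2)[C@@H]2c3c1c(O)cc(O)c3[C@H](c1cc(O)cc(O)c1)[C@H]2c1ccc(O)cc1 | target

Total step count: 12
Longest linear sequence: 12 steps (1 to 18)

Steps most likely to fail

1. Step 9. The arylpalladium may be reduced by formate before it inserts into the hindered tetrasubstituted alkene, and the warm formate medium may erode the configuration at the acidic C–H next to the indenone.

2. Step 7. The alkyne may insert the wrong way round (aryl delivered to the carbon bearing the branched chain), or insertion of the very bulky alkyne may stall. Fallback: from 10, gold-catalysed hydration ((JohnPhos)Au(MeCN)SbF6, aqueous dioxane, 60 °C), in which water adds at the alkyne carbon bearing the 4-methoxyphenyl group, should give the ketone (3S,4S)-4-(3,5-dimethoxyphenyl)-4-{2,4-dimethoxy-6-[tri(propan-2-yl)silyloxy]phenyl}-1,3-bis(4-methoxyphenyl)butan-1-one F1. C-Acylation of its lithium enolate (LiN(SiMe3)2, THF, −78 °C) with 2-bromo-3,5-dimethoxybenzoyl chloride gives the β-diketone 1-(2-bromo-3,5-dimethoxyphenyl)-2-[(1R,2S)-2-(3,5-dimethoxyphenyl)-2-{2,4-dimethoxy-6-[tri(propan-2-yl)silyloxy]phenyl}-1-(4-methoxyphenyl)ethyl]-3-(4-methoxyphenyl)propane-1,3-dione F2. Palladium-catalysed intramolecular addition of the aryl bromide to the 4-methoxyphenyl ketone (Pd(OAc)2, PCy3, Na2CO3, 1-hexanol, DMF) followed by base-mediated dehydration (DBU) returns to the route at 12 with unambiguous regiochemistry.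

3. Step 10. The C8 carbanion may be protonated from the open face rather than front-side (loss of retention), and the acidic diaryl methine C7–H may epimerise in the strongly basic medium. Fallback: from 15, base-free Baeyer–Villiger oxidation (mCPBA, NaHCO3, CH2Cl2), with migration of the tertiary benzylic carbon with retention, should give the spiro-lactone (1S,2S,3S,4'S)-3-(3,5-dimethoxyphenyl)-4,5',6,7'-tetramethoxy-2,4'-bis(4-methoxyphenyl)-2,3-dihydrospiro[indene-1,3'-isochromen]-1'(4'H)-one F3. Hydrogenolysis of its tertiary benzylic C–O bond over Raney nickel (H2, EtOH), which proceeds with retention on this catalyst, returns to the route at 16.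

Further compounds
F1 | step 7 | (3S,4S)-4-(3,5-dimethoxyphenyl)-4-{2,4-dimethoxy-6-[tri(propan-2-yl)silyloxy]phenyl}-1,3-bis(4-methoxyphenyl)butan-1-one | COc1ccc(cc1)C(=O)C[C@H](c1ccc(OC)cc1)[C@@H](c1cc(OC)cc(OC)c1)c1c(O[Si](C(C)C)(C(C)C)C(C)C)cc(OC)cc1OC
F2 | step 7 | 1-(2-bromo-3,5-dimethoxyphenyl)-2-[(1R,2S)-2-(3,5-dimethoxyphenyl)-2-{2,4-dimethoxy-6-[tri(propan-2-yl)silyloxy]phenyl}-1-(4-methoxyphenyl)ethyl]-3-(4-methoxyphenyl)propane-1,3-dione | COc1ccc(cc1)C(=O)C(C(=O)c1cc(OC)cc(OC)c1Br)[C@H](c1ccc(OC)cc1)[C@@H](c1cc(OC)cc(OC)c1)c1c(O[Si](C(C)C)(C(C)C)C(C)C)cc(OC)cc1OC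
F3 | step 10 | (1S,2S,3S,4'S)-3-(3,5-dimethoxyphenyl)-4,5',6,7'-tetramethoxy-2,4'-bis(4-methoxyphenyl)-2,3-dihydrospiro[indene-1,3'-isochromen]-1'(4'H)-one | O=C1c2cc(OC)cc(OC)c2[C@H](c2ccc(OC)cc2)[C@]3(O1)c2cc(OC)cc(OC)c2[C@H](c2cc(OC)cc(OC)c2)[C@H]3c1ccc(OC)cc1
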